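Take the ratio of winter to spring: the catalyst charge stands at 2.11, the product reading at 2.50 h at 1.74. Between these two runs product grows less than catalyst, so find what slips.

| flask | substrate | partner | protic impurity | free catalyst | remark | time |
|---|---|---|---|---|---|---|
| spring | 10 mM | 15 mM | 1 mM | 0.35 mM | run made earlier |  |
| winter | 10 mM | 15 mM | 1 mM | 0.74 mM | run made earlier |  |
| delta | 10 mM | 15.0 mM | 1.00 mM | 0.50 mM |  | 2.5 h |
| epsilon | 10 mM | 15.0 mM | 1.00 mM | 1.0 mM |  | 2.5 h |

| run | time / h | catalyst intermediate C / % | product / % | substrate / % | catalyst intermediate A / % |
|---|---|---|---|---|---|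
| spring | 0.333 | 1.5 | 7.9 | 87.7 | 3.8 |
| spring | 0.833 | 0.5 | 18.6 | 79.8 | 2.1 |
| spring | 1.50 | 1.2 | 28.6 | 68.7 | 3.0 |
| spring | 2.50 | 0 | 39.7 | 56.2 | 2.5 |
| winter | 0.667 | 0.9 | 30.3 | 62.4 | 6.7 |
| winter | 1.33 | 1.8 | 51.6 | 40.9 | 5.5 |
| winter | 2.00 | 0.6 | 63.0 | 30.1 | 6.6 |
| winter | 2.50 | 0 | 69.1 | 25.3 | 6.2 |

(standard deviation of a reading: 1 percentage point)

- which of these there is most of at the end, counted by the substrate in it, delta (catalyst intermediate A / product / substrate / catalyst intermediate C)
- which of these there is most of at the end, counted by the substrate in it, epsilon (catalyst intermediate A / product / substrate / catalyst intermediate C)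
- how much there is at the end of the one of these that leads, in percent of the substrate charged: delta
- how much there is at the end of the one of these that leads, in percent of the substrate charged: epsilon

Read the product columns per catalyst. Over the first readings, spring makes 6.38 h⁻¹ and winter 6.14 h⁻¹, so the two start close. Over the last readings, spring still makes 3.17 h⁻¹, but winter makes 2.02 h⁻¹, less than spring. The comparison drifts: by the suspects, each product takes one substrate and one partner, and winter has made 6.91 mM against spring's 3.97 mM, so its charges have sunk further.

Carry one quantity: N, the turnover number at 2.5 h, product in mM per mM of catalyst charged. Spring gives 11.3, winter 9.34. Draw a straight line through these two readings: N falls with the catalyst charged, at a slope of 5.14 mM⁻¹. The line puts delta at N = 10.6, which is 52.9% product. It puts epsilon at N = 8.00, which is 80.0% product. On these estimates product holds more of the substrate charged than the remainder does, in delta and in epsilon, so I expect product to lead in both. Each end reading carries a scatter of 1 percentage point, and epsilon lies beyond winter on the line, so trust delta more.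

The forecast, holding that “partner is running out”, gives product leading with 52% in delta and product with 81% in epsilon.

Delta ends with product leading at 52.6% and epsilon with product at 81.9%, so N comes to 10.5 in delta and 8.19 in epsilon.

substrate + free catalyst → catalyst intermediate A (k = 213 L mol⁻¹ min⁻¹); partner + catalyst intermediate A → catalyst intermediate B (k = 18.3 L mol⁻¹ min⁻¹); catalyst intermediate B → released group + catalyst intermediate C (k = 7.83 min⁻¹); catalyst intermediate C → free catalyst + product (k = 0.357 min⁻¹); 2 partner → homo dimer (k = 0.535 L mol⁻¹ min⁻¹); partner + protic impurity → quenched reagent (k = 10.5 L mol⁻¹ min⁻¹) Of its partner charge, epsilon keeps 5.60% at the end and delta 13.6%. Put N on the neighbour of epsilon charged with 4.0 mM of protic impurity: it ends at 69.3% product, which is N = 6.93, with 4.0% of its partner left.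

The runs are calculated with made-up constants.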